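## Retrosynthetic overview

1. Aplyviolene ⇐ a 2-acetoxy-5-methoxy-oxolane carrying a cis CH2CO2tBu arm. The δ-lactone bridge of the dioxabicyclo[3.2.1]octanone is closed last by Lewis-acid transacetalization.
2. That oxolane ⇐ a trisubstituted γ-butanolide, by lactone reduction and anomeric acetylation.
3. The butanolide ⇐ a chiral vinyl bromide plus an (S)-5-methoxybutenolide, joined by one radical cascade. A 7-exo cyclization closes the seven-membered ring, and the resulting tertiary radical is trapped by the butenolide (quaternary carbon and the adjacent CH).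
4. The vinyl bromide ⇐ a 3-substituted 1-methylcyclopentene ⇐ a keto-aldehyde made by organocatalytic Michael addition of 3,3-dimethylpent-4-enal to methyl vinyl ketone (first stereocenter).
5. The butenolide ⇐ furan-2(5H)-one, with its acetal stereocenter set by organocatalytic dynamic kinetic acetalization. Ring order: cyclopentene → cycloheptane → (oxolane carried in) → lactone bridge.

Assumption: compounds 1, 3, 6, 8 and 10 are taken as commercial achiral materials; the catalyst enantiomer in step 8 is the one that gives the (S)-acetal.

## Route

Step 1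
Reactants: 1, methyl 3,3-dimethylpent-4-enoate
Product: 2, 3,3-dimethylpent-4-enal
Conditions: DIBAL-H (1.05 equiv), CH2Cl2, −78 °C; Rochelle salt
Reagents that add atoms: none
Why: Low-temperature DIBAL half-reduction of an ester stops at the aluminium hemiacetal and releases the aldehyde on work-up; no stereocenter.

Step 2
Reactants: 2, 3,3-dimethylpent-4-enal; 3, methyl vinyl ketone
Product: 4, (S)-2-(2-methylbut-3-en-2-yl)-5-oxohexanal
Conditions: (S)-α,α-diphenylprolinol methyl ether (10 mol%), ethyl 3,4-dihydroxybenzoate (20 mol%), neat, 4 °C
Reagents that add atoms: none (all heavy atoms come from 2 and 3)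
Why: Enamine-catalysed asymmetric Michael addition of an aldehyde to an enone; the (E)-enamine is shielded on one face by the CPh2OMe group, so the enone adds to the open (Si) face and sets the first stereocenter (the future ring-fusion CH next to CMe2) as S.

Step 3
Reactants: 4
Product: 5, (R)-1-methyl-3-(2-methylbut-3-en-2-yl)cyclopent-1-ene
Conditions: TiCl3(DME)1.5, Zn–Cu, DME, reflux, slow addition of 4
Reagents that add atoms: none
Why: Intramolecular McMurry coupling of the 1,5-keto-aldehyde (Ti pinacolate, then deoxygenation) gives the cyclopentene with the double bond fixed between the methyl-bearing carbon and the carbon next to the stereocenter; the stereocenter is untouched (S→R is only a CIP priority change).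

Step 4
Reactants: 5; 6, 2,3-dibromoprop-1-ene
Product: 7, (R)-3-(6-bromo-2-methylhept-6-en-2-yl)-1-methylcyclopent-1-ene
Conditions: Cp2Zr(H)Cl, THF, rt; then CuBr·SMe2 (10 mol%), 6, 0 °C → rt
Reagents that add atoms: none (all heavy atoms from 5 and 6; H from Cp2Zr(H)Cl)
Why: Schwartz hydrozirconation is selective for the monosubstituted vinyl group over the trisubstituted ring alkene, and the primary alkylzirconocene undergoes Cu-catalysed allylic substitution to install the 2-bromoallyl terminus; stereocenter unaffected.

Step 5
Reactants: 8, furan-2(5H)-one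
Product: 9, 3-bromofuran-2(5H)-one
Conditions: Br2, CH2Cl2, 0 °C → rt; then Et3N, 0 °C
Reagents that add atoms: bromine, BrBr
Why: Bromine addition to the butenolide alkene followed by E1cB loss of HBr (α-proton, β-bromide) gives the α-bromobutenolide.

Step 6
Reactants: 9; 10, tert-butyl bromoacetate
Product: 11, tert-butyl 2-(2-oxo-2,5-dihydrofuran-3-yl)acetate
Conditions: 10, Zn dust, TMSCl (cat.), THF (Reformatsky reagent); then 9, Pd(dba)2/QPhos (2 mol%), THF, rt
Reagents that add atoms: none (all heavy atoms from 9 and 10)
Why: Negishi-type Pd coupling of a zinc ester enolate with a vinyl bromide; the conditions are non-basic, so the butenolide double bond does not migrate.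

Step 7
Reactants: 11
Product: 12, tert-butyl 2-(5-bromo-2-oxo-2,5-dihydrofuran-3-yl)acetate (racemic)
Conditions: NBS (1.05 equiv), AIBN (cat.), PhCF3, 80 °C; used crude
Reagents that add atoms: N-bromosuccinimide, O=C1CCC(=O)N1Br
Why: Wohl–Ziegler bromination at the γ-carbon (allylic and α to the ring oxygen, the most electron-rich C–H), as for the analogous 3-methylbutenolide.

Step 8
Reactants: 12
Product: 13, tert-butyl 2-[(5S)-5-methoxy-2-oxo-2,5-dihydrofuran-3-yl]acetate
Conditions: chiral bifunctional thiourea–quaternary ammonium salt (5 mol%), MeOH (3 equiv), K2CO3, toluene, −20 °C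
Reagents that add atoms: methanol, CO
Why: Organocatalytic dynamic kinetic acetalization; the γ-bromobutenolide racemises by bromide exchange while the chiral ion-pair catalyst delivers methanol to one enantiomer, setting the acetal stereocenter as S.

Step 9
Reactants: 7; 13 (3 equiv)
Product: 14, tert-butyl 2-[(3R,4R,5S)-5-methoxy-2-oxo-4-[(1R,3aR,8aS)-1,4,4-trimethyl-8-methylidenedecahydroazulen-1-yl]oxolan-3-yl]acetate
Conditions: Bu3SnH (1.3 equiv) and AIBN (0.2 equiv) added by syringe pump over 10 h to 7 (0.01 M) and 13 in PhH, 80 °C
Reagents that add atoms: none (all heavy atoms from 7 and 13; H from Bu3SnH)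
Why: Proposed new method: a radical cyclization/intermolecular Giese coupling cascade — Bu3Sn• abstracts Br to give a vinyl σ-radical that cyclises 7-exo-trig onto the CH carbon of the methylcyclopentene on the tether face (cis ring fusion, exocyclic methylene in place; the gem-dimethyl carbon blocks 1,5-H transfer), the resulting tertiary radical adds through the convex face of the cis-hydroazulene to C4 of 13 anti to the 5-OMe group (sets the quaternary carbon R and lactone C4 R), and the α-lactone radical takes H from Bu3SnH anti to the new bulky group (arm cis to it, C3 R); closest known reactions are the Stork vinyl-radical cyclization and the Giese addition of tertiary radicals to 5-alkoxybutenolides.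

Step 10
Reactants: 14
Product: 15, tert-butyl 2-[(3R,4R,5S)-2-hydroxy-5-methoxy-4-[(1R,3aR,8aS)-1,4,4-trimethyl-8-methylidenedecahydroazulen-1-yl]oxolan-3-yl]acetate (anomeric mixture at C2)
Conditions: DIBAL-H (1.3 equiv), CH2Cl2, −78 °C; Rochelle salt; used directly
Reagents that add atoms: none
Why: DIBAL reduces the γ-lactone to the lactol (stable aluminate at −78 °C) faster than the hindered tert-butyl ester; the methyl acetal and alkene are inert and the set stereocenters are untouched.

Step 11
Reactants: 15
Product: 16, tert-butyl 2-[(2S,3R,4R,5S)-2-acetoxy-5-methoxy-4-[(1R,3aR,8aS)-1,4,4-trimethyl-8-methylidenedecahydroazulen-1-yl]oxolan-3-yl]acetate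
Conditions: Ac2O, pyridine, DMAP (cat.), CH2Cl2, 0 °C
Reagents that add atoms: acetic anhydride, CC(=O)OC(C)=O
Why: The lactol anomers equilibrate and acylation takes the less hindered one, trans to the adjacent CH2CO2tBu arm and away from the crowded face, fixing the acetoxy carbon as S.

Step 12
Reactants: 16
Product: 17, aplyviolene, (1S,5R,6S,8R)-3-oxo-8-[(1R,3aR,8aS)-1,4,4-trimethyl-8-methylidenedecahydroazulen-1-yl]-2,7-dioxabicyclo[3.2.1]octan-6-yl acetate
Conditions: TMSOTf (1.2 equiv), 2,6-di-tert-butyl-4-methylpyridine (2 equiv), CH2Cl2, −78 → −20 °C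
Reagents that add atoms: none (MeOH and isobutene are lost)
Why: Lewis-acid transacetalization/lactonization; TMSOTf ionises the methyl acetal (more basic than the anomeric acetate), the oxocarbenium ion is captured by the carbonyl oxygen of the cis tert-butyl ester, which loses isobutene, so the lactone bridge forms on the arm face (acetal carbon inverted to S) under buffered conditions that spare the methylidene; the [3.3.0] alternative would put the hydroazulene on the concave face.

## Compound list

1 | methyl 3,3-dimethylpent-4-enoate | COC(=O)CC(C)(C)C=C | starting material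
2 | 3,3-dimethylpent-4-enal | O=CCC(C)(C)C=C | intermediate
3 | methyl vinyl ketone | CC(=O)C=C | starting material
4 | (S)-2-(2-methylbut-3-en-2-yl)-5-oxohexanal | O=C[C@H](C(C)(C)C=C)CCC(C)=O | intermediate
5 | (R)-1-methyl-3-(2-methylbut-3-en-2-yl)cyclopent-1-ene | CC1=C[C@H](C(C)(C)C=C)CC1 | intermediate
6 | 2,3-dibromoprop-1-ene | C=C(Br)CBr | starting material
7 | (R)-3-(6-bromo-2-methylhept-6-en-2-yl)-1-methylcyclopent-1-ene | CC1=C[C@H](C(C)(C)CCCC(Br)=C)CC1 | intermediate
8 | furan-2(5H)-one | O=C1OCC=C1 | starting material
9 | 3-bromofuran-2(5H)-one | O=C1OCC=C1Br | intermediate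
10 | tert-butyl bromoacetate | BrCC(=O)OC(C)(C)C | starting material
11 | tert-butyl 2-(2-oxo-2,5-dihydrofuran-3-yl)acetate | O=C1OCC=C1CC(=O)OC(C)(C)C | intermediate
12 | tert-butyl 2-(5-bromo-2-oxo-2,5-dihydrofuran-3-yl)acetate (racemic) | O=C1OC(Br)C=C1CC(=O)OC(C)(C)C | intermediate
13 | tert-butyl 2-[(5S)-5-methoxy-2-oxo-2,5-dihydrofuran-3-yl]acetate | CO[C@H]1OC(=O)C(CC(=O)OC(C)(C)C)=C1 | intermediate
14 | tert-butyl 2-[(3R,4R,5S)-5-methoxy-2-oxo-4-[(1R,3aR,8aS)-1,4,4-trimethyl-8-methylidenedecahydroazulen-1-yl]oxolan-3-yl]acetate | C=C1CCCC(C)(C)[C@@H]2CC[C@@](C)([C@@H]3[C@@H](OC)OC(=O)[C@@H]3CC(=O)OC(C)(C)C)[C@H]12 | intermediate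
15 | tert-butyl 2-[(3R,4R,5S)-2-hydroxy-5-methoxy-4-[(1R,3aR,8aS)-1,4,4-trimethyl-8-methylidenedecahydroazulen-1-yl]oxolan-3-yl]acetate (anomeric mixture) | C=C1CCCC(C)(C)[C@@H]2CC[C@@](C)([C@@H]3[C@@H](OC)OC(O)[C@@H]3CC(=O)OC(C)(C)C)[C@H]12 | intermediate
16 | tert-butyl 2-[(2S,3R,4R,5S)-2-acetoxy-5-methoxy-4-[(1R,3aR,8aS)-1,4,4-trimethyl-8-methylidenedecahydroazulen-1-yl]oxolan-3-yl]acetate | C=C1CCCC(C)(C)[C@@H]2CC[C@@](C)([C@@H]3[C@@H](OC)O[C@@H](OC(C)=O)[C@@H]3CC(=O)OC(C)(C)C)[C@H]12 | intermediate
17 | aplyviolene | C=C1CCCC(C)(C)[C@@H]2CC[C@@](C)([C@@H]3[C@@H]4OC(=O)C[C@H]3[C@H](OC(C)=O)O4)[C@H]12 | target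

## Summary

Total steps: 12.
Longest linear sequence: 8 steps (1→2→4→5→7→14→15→16→17; the butenolide branch 8→13 is also 4 steps before the coupling).

Steps most likely to fail:

1. **Step 9 (proposed cascade).** Risks are premature Sn–H reduction of the vinyl radical, 1,6-H transfer from the allylic ring C–H, and direct addition of the vinyl radical to 13. Fallback (known chemistry): separate ring formation from coupling. Close the seven-membered ring by a tin-hydride Stork vinyl-radical cyclization onto an ester-activated ring alkene (an analogue of 7 with CO2Me in place of the ring methyl), C-methylate the ester enolate, hydrolyse, form the N-acyloxyphthalimide, and couple with 13 by the established visible-light photoredox decarboxylative Giese reaction of tertiary radicals.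

2. **Step 12 (bicyclization).** Risks are competing ionization of the anomeric acetate, formation of the [3.3.0] lactone, and sensitivity of the product. Fallback: reverse the order. Unmask the acid and lactonise the lactol/methyl acetal 15 under mild Brønsted acid to the bicyclic lactol first, then introduce the acetate last by anomeric activation (DAST to the fluoride, then AcOH/BF3·OEt2), with acetate entering from the open exo face.

3. **Step 8 (dynamic kinetic acetalization).** Enantioselectivity on this ester-bearing substrate with methanol is untested. Fallback: hydrolyse 12 to the γ-hydroxybutenolide and run a lipase-catalysed dynamic kinetic acetylation to the (S)-5-acetoxybutenolide. Use that as the radical acceptor, then exchange the acetoxy for methoxy (MeOH, PPTS) after the coupling, where the acetal configuration no longer matters.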